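**Retrosynthetic overview**
1. Target 17 ⇒ α-hydroxy ketone 16 (chelation-controlled reduction sets C1') ⇒ aryl bromide 12 + methyl (R)-lactate 13 (C5–C1' bond, C2' from the chiral pool).
2. 12 ⇒ cyclic acetal 10 + veratrole 11 (Friedel–Crafts arylation at C2, trans to the C3 methyl).
3. 10 ⇒ (E)-propenylarene 7: an enantioselective oxidative 1,2-aryl shift makes the C3–C3a bond and the C3 stereocenter, then O1 closes onto C2. The dihydrofuran ring is the only ring formed; both benzene rings come from catechol.
4. 7 ⇒ catechol 1 (via guaiacol, bromination, iodination, Suzuki coupling with (E)-propenylboronic acid 5, acetylation); 11 ⇒ catechol 1.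

Assumption: the chiral iodane of step 6 is made beforehand from 2-iodoresorcinol and methyl lactate (Mitsunobu etherification, then oxidation to the diacetate) and is counted as a reagent.

**Step 1**
Reactants: 1 catechol (benzene-1,2-diol)
Product: 2 guaiacol (2-methoxyphenol)
Conditions: Me2SO4 (1.0 equiv), NaOH (1.0 equiv), H2O/PhNO2, 45 °C
Reagents that add atoms: dimethyl sulfate, COS(=O)(=O)OC
Why: Williamson ether synthesis on the catechol monoanion; guaiacol is less acidic and passes into the organic layer, which holds back the second methylation (catechol and veratrole are removed by base extraction and distillation).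

**Step 2**
Reactants: 2 guaiacol
Product: 3 4-bromo-2-methoxyphenol
Conditions: NBS (1.0 equiv), MeCN, −20 → 0 °C
Reagents that add atoms: N-bromosuccinimide, O=C1CCC(=O)N1Br
Why: Electrophilic aromatic bromination, directed para to the free hydroxyl, which is the stronger donor.

**Step 3**
Reactants: 3 4-bromo-2-methoxyphenol
Product: 4 4-bromo-2-iodo-6-methoxyphenol
Conditions: NIS (1.05 equiv), TsOH·H2O (10 mol%), MeCN, 23 °C
Reagents that add atoms: N-iodosuccinimide, O=C1CCC(=O)N1I
Why: Electrophilic aromatic iodination ortho to the hydroxyl with the para position blocked, the same site that takes the second halogen when guaiacol is dibrominated.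

**Step 4**
Reactants: 4 4-bromo-2-iodo-6-methoxyphenol; 5 (E)-prop-1-en-1-ylboronic acid
Product: 6 4-bromo-2-methoxy-6-[(E)-prop-1-en-1-yl]phenol
Conditions: Pd(dppf)Cl2 (3 mol%), K2CO3 (3 equiv), dioxane/H2O 4:1, 60 °C
Reagents that add atoms: none
Why: Suzuki–Miyaura coupling; oxidative addition at C–I is far faster than at C–Br and the E geometry of the boronic acid is retained.

**Step 5**
Reactants: 6 4-bromo-2-methoxy-6-[(E)-prop-1-en-1-yl]phenol
Product: 7 4-bromo-2-methoxy-6-[(E)-prop-1-en-1-yl]phenyl acetate
Conditions: Ac2O (1.2 equiv), pyridine, DMAP (5 mol%), CH2Cl2, 0 → 23 °C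
Reagents that add atoms: acetic anhydride, CC(=O)OC(C)=O
Why: O-acylation; the acetate protects the phenol from oxidation and stops O1 from attacking C-β in step 6.

**Step 6**
Reactants: 7 4-bromo-2-methoxy-6-[(E)-prop-1-en-1-yl]phenyl acetate
Product: 10 (3S)-5-bromo-2,7-dimethoxy-3-methyl-2,3-dihydro-1-benzofuran (both C2 epimers), via acetoxy dimethyl acetal 8 (not isolated), via phenol dimethyl acetal 9 (not isolated)
Conditions: ArI(OAc)2 [ArI = C2-symmetric dimethyl 2,2'-[(2-iodo-1,3-phenylene)bis(oxy)]dipropanoate] (1.0 equiv, the enantiomer that gives the S acetal 8), TfOH (2.0 equiv), MeOH (4 equiv), CH2Cl2, −78 → −30 °C; then MeOH (excess), 23 °C, 3 h; NaHCO3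
Reagents that add atoms: methanol, CO
Why: Proposed new method: a lactate-derived chiral aryl-λ3-iodane effects an enantioselective oxidative 1,2-aryl shift of an ortho-acyloxy (E)-1-propenylarene, and the product is closed in the same pot to the cyclic acetal; the activated iodane adds to the C-β Si face while methanol adds anti at C-α, the arene then displaces the iodanyl group at C-β with inversion through a phenonium ion, methanol opens that ion at the oxygen-stabilised C-α to give 8 with the new benzylic stereocenter (C3) S, and acid methanolysis of the acetate (to 9) lets O1 close the five-membered acetal 10; the closest known chemistry is the racemic oxidative rearrangement of β-methylstyrenes to 2-arylpropanal acetals with PhI(OH)OTs in methanol and the enantioselective rearrangement of 1,1-disubstituted alkenes to α-aryl ketones with lactate-based iodanes, so the sense of induction must be confirmed on the first run.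

**Step 7**
Reactants: 1 catechol
Product: 11 veratrole (1,2-dimethoxybenzene)
Conditions: MeI (2.5 equiv), K2CO3 (3 equiv), acetone, reflux
Reagents that add atoms: iodomethane, CI
Why: Exhaustive Williamson O-methylation of both phenols.

**Step 8**
Reactants: 10 (3S)-5-bromo-2,7-dimethoxy-3-methyl-2,3-dihydro-1-benzofuran; 11 veratrole (4 equiv)
Product: 12 (2S,3S)-5-bromo-2-(3,4-dimethoxyphenyl)-7-methoxy-3-methyl-2,3-dihydro-1-benzofuran
Conditions: TfOH (5 mol%), CH2Cl2, −40 → −10 °C
Reagents that add atoms: none
Why: Friedel–Crafts arylation of the cyclic oxocarbenium ion formed from the acetal; veratrole attacks through C4 (para to a methoxy group) on the face anti to the C3 methyl, which sets C2 as S (2,3-trans, also the thermodynamic isomer).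

**Step 9**
Reactants: 12 (2S,3S)-5-bromo-2-(3,4-dimethoxyphenyl)-7-methoxy-3-methyl-2,3-dihydro-1-benzofuran; 13 methyl (R)-lactate
Product: 16 (2R)-1-[(2S,3S)-2-(3,4-dimethoxyphenyl)-7-methoxy-3-methyl-2,3-dihydro-1-benzofuran-5-yl]-2-hydroxypropan-1-one, via chloromagnesium alkoxide of the Weinreb amide 14 (not isolated), via aryllithium 15 (not isolated)
Conditions: 13 (1.5 equiv), MeNHOMe·HCl (1.5 equiv), iPrMgCl (4.5 equiv), THF, −20 °C; in a second flask 12, n-BuLi (1.05 equiv), THF, −78 °C; second solution transferred onto the first, −78 → −20 °C; aq. NH4Cl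
Reagents that add atoms: none
Why: Bromine–lithium exchange followed by a Weinreb ketone synthesis on the amide made in situ from the ester; the magnesium-chelated tetrahedral intermediate stops at the ketone, and the lactate stereocenter, held as its alkoxide, is not enolised, so C2' stays R.

**Step 10**
Reactants: 16 (2R)-1-[(2S,3S)-2-(3,4-dimethoxyphenyl)-7-methoxy-3-methyl-2,3-dihydro-1-benzofuran-5-yl]-2-hydroxypropan-1-one
Product: 17 (1S,2R)-1-[(2S,3S)-2-(3,4-dimethoxyphenyl)-7-methoxy-3-methyl-2,3-dihydro-1-benzofuran-5-yl]propane-1,2-diol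
Conditions: Zn(BH4)2 (1.5 equiv), Et2O, −20 → 0 °C; aq. NH4Cl
Reagents that add atoms: none
Why: Chelation-controlled (Cram chelate) reduction; zinc bridges the carbonyl and the α-hydroxyl and hydride arrives anti to the methyl group, giving the anti (erythro) diol with C1' S.

**Compound list**
1 | catechol (benzene-1,2-diol) | Oc1ccccc1O | starting material
2 | guaiacol (2-methoxyphenol) | COc1ccccc1O | intermediate
3 | 4-bromo-2-methoxyphenol | COc1cc(Br)ccc1O | intermediate
4 | 4-bromo-2-iodo-6-methoxyphenol | COc1cc(Br)cc(I)c1O | intermediate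
5 | (E)-prop-1-en-1-ylboronic acid | C/C=C/B(O)O | starting material
6 | 4-bromo-2-methoxy-6-[(E)-prop-1-en-1-yl]phenol | C/C=C/c1cc(Br)cc(OC)c1O | intermediate
7 | 4-bromo-2-methoxy-6-[(E)-prop-1-en-1-yl]phenyl acetate | C/C=C/c1cc(Br)cc(OC)c1OC(C)=O | intermediate
8 | 4-bromo-2-[(2S)-1,1-dimethoxypropan-2-yl]-6-methoxyphenyl acetate | COC(OC)[C@@H](C)c1cc(Br)cc(OC)c1OC(C)=O | intermediate (not isolated)
9 | 4-bromo-2-[(2S)-1,1-dimethoxypropan-2-yl]-6-methoxyphenol | COC(OC)[C@@H](C)c1cc(Br)cc(OC)c1O | intermediate (not isolated)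
10 | (3S)-5-bromo-2,7-dimethoxy-3-methyl-2,3-dihydro-1-benzofuran (both C2 epimers) | COC1Oc2c(OC)cc(Br)cc2[C@@H]1C | intermediate
11 | veratrole (1,2-dimethoxybenzene) | COc1ccccc1OC | intermediate
12 | (2S,3S)-5-bromo-2-(3,4-dimethoxyphenyl)-7-methoxy-3-methyl-2,3-dihydro-1-benzofuran | COc1ccc([C@H]2Oc3c(OC)cc(Br)cc3[C@@H]2C)cc1OC | intermediate
13 | methyl (R)-lactate | C[C@@H](O)C(=O)OC | starting material
14 | chloromagnesium alkoxide of (2R)-2-hydroxy-N-methoxy-N-methylpropanamide | C[C@@H](O[Mg]Cl)C(=O)N(C)OC | intermediate (not isolated)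
15 | [(2S,3S)-2-(3,4-dimethoxyphenyl)-7-methoxy-3-methyl-2,3-dihydro-1-benzofuran-5-yl]lithium | COc1ccc([C@H]2Oc3c(OC)cc([Li])cc3[C@@H]2C)cc1OC | intermediate (not isolated)
16 | (2R)-1-[(2S,3S)-2-(3,4-dimethoxyphenyl)-7-methoxy-3-methyl-2,3-dihydro-1-benzofuran-5-yl]-2-hydroxypropan-1-one | COc1ccc([C@H]2Oc3c(OC)cc(C(=O)[C@@H](C)O)cc3[C@@H]2C)cc1OC | intermediate
17 | (1S,2R)-1-[(2S,3S)-2-(3,4-dimethoxyphenyl)-7-methoxy-3-methyl-2,3-dihydro-1-benzofuran-5-yl]propane-1,2-diol | COc1ccc([C@H]2Oc3c(OC)cc([C@H](O)[C@@H](C)O)cc3[C@@H]2C)cc1OC | target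

**Totals**
Total steps: 10. Longest linear sequence: 9 (steps 1–6, 8, 9, 10).

**Steps most likely to fail**

Step 6 (the proposed new step). The risks are a low enantioselectivity, competing 1,2-dimethoxylation by methanol at C-β, and loss of optical purity through an enol ether during the acidic second stage. The fallback uses known chemistry, sets out from 7 and comes back at 12. Compound 7 is rearranged with achiral PhI(OH)OTs in MeOH at 23 °C, the known racemic oxidative 1,2-aryl shift of β-methylstyrenes, which gives the racemic acetoxy dimethyl acetal F1. Methanolysis with K2CO3 in MeOH gives the racemic phenol dimethyl acetal F2, and a catalytic amount of TsOH closes it to the racemic cyclic acetal F3. Step 8 run on F3 gives the racemic trans product, that is 12 together with its (2R,3R)-enantiomer F4. Preparative SFC on an amylose-carbamate chiral stationary phase removes F4 and delivers 12, so stereocontrol moves from asymmetric induction to resolution.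

Step 8. The oxocarbenium ion can lose the C3 proton to give the aromatic 3-methylbenzofuran, which destroys C3, and the product can reopen at C2 and take up a second veratrole. The fallback replaces the electrophilic arylation by an organometallic addition; it sets out from 10 and comes back at 12. Compound 10 is hydrolysed (1 M HCl, THF, 23 °C) to the lactol F5. Veratrole 11 is brominated with NBS in MeCN to 4-bromo-1,2-dimethoxybenzene F6, which with Mg in THF gives the Grignard reagent F7. Three equivalents of F7 are added to F5 at −78 → 0 °C; the first opens the lactol to the phenoxide aldehyde and the next adds to the carbonyl, giving the diol F8 as a mixture at the carbinol carbon. TsOH·H2O (10 mol%) in CH2Cl2 then ionises the benzylic alcohol, and the phenol closes the ring trans to the methyl group to give 12.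

Step 9. The aryllithium must add once to an amide formed in situ, and the α-hydroxy ketone 16 can epimerise at C2' on work-up. The fallback builds the side chain by catalyst control in place of the chiral pool; it sets out from 12 and comes back at 17, so step 10 is also bypassed. Sonogashira coupling of 12 with propyne (Pd(PhCN)2Cl2, P(t-Bu)3, CuI, iPr2NH, dioxane, 23 °C) gives the propynyl arene F9. Buffered KMnO4 (NaHCO3, MgSO4, acetone/H2O, 0 °C) oxidises the alkyne to the 1,2-diketone F10. Transfer hydrogenation with RuCl[(R,R)-TsDPEN](p-cymene) in HCO2H/Et3N at 40 °C reduces both carbonyls, with dynamic kinetic resolution of the intermediate hydroxy ketone, to the anti (1S,2R)-diol 17.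

**Further compounds**
F1 | step 6 | racemic 4-bromo-2-(1,1-dimethoxypropan-2-yl)-6-methoxyphenyl acetate | COC(OC)C(C)c1cc(Br)cc(OC)c1OC(C)=O
F2 | step 6 | racemic 4-bromo-2-(1,1-dimethoxypropan-2-yl)-6-methoxyphenol | COC(OC)C(C)c1cc(Br)cc(OC)c1O
F3 | step 6 | racemic 5-bromo-2,7-dimethoxy-3-methyl-2,3-dihydro-1-benzofuran | COC1Oc2c(OC)cc(Br)cc2C1C
F4 | step 6 | (2R,3R)-5-bromo-2-(3,4-dimethoxyphenyl)-7-methoxy-3-methyl-2,3-dihydro-1-benzofuran | COc1ccc([C@@H]2Oc3c(OC)cc(Br)cc3[C@H]2C)cc1OC
F5 | step 8 | (3S)-5-bromo-7-methoxy-3-methyl-2,3-dihydro-1-benzofuran-2-ol | OC1Oc2c(OC)cc(Br)cc2[C@@H]1C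
F6 | step 8 | 4-bromo-1,2-dimethoxybenzene | COc1ccc(Br)cc1OC
F7 | step 8 | (3,4-dimethoxyphenyl)magnesium bromide | COc1ccc([Mg]Br)cc1OC
F8 | step 8 | 4-bromo-2-[(2S)-1-(3,4-dimethoxyphenyl)-1-hydroxypropan-2-yl]-6-methoxyphenol | COc1ccc(C(O)[C@@H](C)c2cc(Br)cc(OC)c2O)cc1OC
F9 | step 9 | (2S,3S)-2-(3,4-dimethoxyphenyl)-7-methoxy-3-methyl-5-(prop-1-yn-1-yl)-2,3-dihydro-1-benzofuran | COc1ccc([C@H]2Oc3c(OC)cc(C#CC)cc3[C@@H]2C)cc1OC
F10 | step 9 | 1-[(2S,3S)-2-(3,4-dimethoxyphenyl)-7-methoxy-3-methyl-2,3-dihydro-1-benzofuran-5-yl]propane-1,2-dione | COc1ccc([C@H]2Oc3c(OC)cc(C(=O)C(C)=O)cc3[C@@H]2C)cc1OC
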